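## Analysis of the target

Betaethrin E (16) is an achiral diaryl ether made of two benzene rings. Ring B is a methyl benzoate with the ester at C1, a free hydroxyl at C2, a methyl at C4 and the ether oxygen at C6. Ring A is a benzyl palmitate with the acyloxymethyl group at C1', a methoxy group at C3', a free hydroxyl at C5' and the ether oxygen at C6'. There is no stereocentre, so the problems are regiochemistry and chemoselectivity only. The sensitive groups are the benzylic long-chain ester (labile to base, to transesterification and to hydrogenolysis), the ring B methyl ester, two free phenols and an electron-rich ring A that is easily attacked by electrophiles. The difficulty lies in the ether: its oxygen is flanked by the ester on ring B and by the benzylic carbon and an oxygen on ring A, so joining two finished rings would mean a crowded C–O coupling between poorly matched partners. In addition, ring A carries three oxygens that must all end up different. The route rests on the pattern of ring A: oxygens at C3' and C5' in a 1,3-relationship, and the aryloxy carbon C6' next to the carbon-bearing C1'. This is what results when a chain with a carbonyl on every second carbon, ending in an aryloxymethylene, closes on itself by forming the C1'–C6' bond. Ring B with its ether oxygen already attached is available as the symmetric diphenol 1.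

## Retrosynthetic reasoning

**16 to 15.** The two phenols are unmasked last. Both are carried as the same acetal, so one operation frees them, and no free phenol is present when hydride or an acid chloride is used. The forward step has to cleave two aryl acetals without touching the benzylic ester.

**15 to 13 and 14.** The ester C–O bond of the benzylic palmitate is cut. Acylation of the primary alcohol 13 with 14 is placed late, so that the lipophilic, base-labile ester is not carried through the basic steps.

**13 to 12.** The hydroxymethyl group at C1' is traced back to a methyl ester, because the ring-forming step needs a non-enolisable carbonyl terminus. The forward reduction must distinguish two methyl esters. The ring A ester has one ortho substituent and only meta oxygens. The ring B ester sits between two ortho oxygens that shield it and deactivate it.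

**12 to 11 to 10.** The two ring A oxygens are differentiated after the ring is made: a methoxymethyl group on the hindered hydroxyl of 11, and before that a methyl group on the open hydroxyl of 10. The handle is steric. The oxygen that becomes the C3' methoxy lies between two ring CH groups, while the other is next to the bulky aryloxy group.

**10 to 8 (key disconnection).** The ring A bond between the ester-bearing carbon and the aryloxy-bearing carbon (C1'–C6') is cut, and the two phenolic carbons are returned to ketones. Ring A unfolds to the linear 2,4,6-triketo ester 8, whose C7 is an aryloxymethylene.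
- This is the only ring bond whose cleavage gives a chain with alternating carbonyls and puts the ether oxygen on a terminal, enolisable carbon.
- The other terminus is an ester with no enolisable carbon, so only one aldol folding exists.
- The gain is the whole of ring A with its oxygens in place, and a crowded diaryl ether that is never made by arylation.
- The forward reaction must be a C-aldol of C7 onto the C2 ketone followed by dehydration and enolisation. It must win over O-cyclisation and over acyl substitution at either ester.

**8 to 4 and 5.** The chain is cut between C5 and C6. The forward reaction is acylation of the terminal carbon of the dianion 6 of the diketo ester 5 by the N-methoxy-N-methylamide 4. The aryloxymethylene comes in on the acyl donor, so the question of which end of an unsymmetrical ketone is extended does not arise. The chelated adduct 7 holds the new carbonyl masked until work-up.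

**4 to 2 and 3.** The alkyl C–O bond of the aryloxyacetyl unit is cut, not the aryl C–O bond. The forward step is a plain O-alkylation of phenol 2 with chloroacetamide 3.

**2 to 1.** The methoxymethyl ether is removed to reveal the symmetric diphenol 1. The forward step is a mono-protection that breaks the symmetry, so that the second phenol can become the ether oxygen.

## Alternatives that were turned down

**Alternative 1:** Ring B is cut across its C1–C6 and C4–C5 bonds into the electron-poor 2-pyranone A2 and the aryl ethynyl ether A3, which already carries a complete, protected ring A.
- Forward step: a [4+2] cycloaddition joins the nucleophilic alkyne terminus to the methyl-bearing pyranone carbon and the oxygen-bearing alkyne carbon to the ester-bearing one. Decarboxylative cycloreversion then gives the pentasubstituted benzoate A1.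
- For it: it is convergent, the ether oxygen travels on the alkyne so no hindered C–O coupling is needed, and the polarisation of both partners fixes the regiochemistry of ring B. On convergence it is stronger than the chosen route.
- Against it: A3 needs a fully differentiated 1,2,3,5-tetrasubstituted ring A phenol, whose three different oxygens are the hard part of the molecule and would need a separate multistep synthesis. Converting a doubly ortho-substituted phenol into an ethynyl ether is lengthy, and such ethers hydrate and rearrange easily. The cycloaddition needs heat that an acyloxy pyranone, a silyl ether and an ynol ether may not all survive. Afterwards three orthogonal protecting groups (pivalate, silyl ether, acetal) must be removed or exchanged in the presence of a methyl ester.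
- Comparison: the chosen route creates the ring A oxygenation in the ring-forming step from stock materials and uses one protecting-group type.

**Alternative 2:** The diaryl ether C6–O bond and the C1–carboxyl bond of ring B are cut together, giving the ortho-silyl aryl triflate A5 and the ring A phenol A6.
- Forward step: fluoride releases the aryne from A5. The phenoxide of A6 adds at the aryne carbon remote from the acetal oxygen. The resulting aryl anion, stabilised between two oxygens, is carboxylated in the same flask to give acid A4.
- For it: the hindered ether and the carboxyl group are set in one operation, arynes accept crowded nucleophiles, and the regiochemistry has a sound inductive basis. On directness of the central bond formation it is stronger than the chosen route.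
- Against it: the phenoxide itself reacts reversibly with the carboxylating gas, which lowers its nucleophilicity. The aryl anion can be protonated instead of carboxylated. Both A5 and A6 need several steps each, and A6 again demands a fully differentiated ring A. The end game would have to free the benzylic alcohol and acylate it next to phenols that carry the same kind of acetal.
- Comparison: the chosen route takes ring B ready-made with its own oxygen and needs neither an aryne precursor nor a prefabricated ring A.

**Alternative 3:** Ring A is cut at C4'–C5', C2'–C3' and C5'–C6' into the diazo enone A8 and methoxyethyne A9.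
- Forward step: irradiation brings about Wolff rearrangement of A8 to a vinylketene that already carries the aryloxy group. Cycloaddition with A9, four-electron ring opening of the cyclobutenone and six-electron ring closure then give phenol A7.
- For it: A7 is constitutionally the same as compound 11. The C3' methoxy and C5' hydroxyl arrive already distinguished, which removes the selective methylation of the chosen route. On this point it is clearly stronger.
- Against it: A8 is a beta-aryloxy enone with a diazoacetyl group and an ester on the same carbon. Making it would need several steps of addition–elimination and diazo chemistry on a vinylogous aryl ester that readily exchanges its aryloxy group. A9 is volatile and unstable. The ketene has competing closures onto its own ester carbonyl.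
- Comparison: the chosen route reaches its ring-closure precursor in three steps from stock chemicals and concentrates the uncertainty in one thermal, base-mediated step.

Key step: step 4

Remark: compound 8 is drawn in its all-keto form but is expected to exist mainly as enol tautomers; this does not change the reactivity argument. The target has no stereocentre.

## Route

Step 1
Reactants: 1 methyl 2,6-dihydroxy-4-methylbenzoate
Product: 2 methyl 2-hydroxy-6-(methoxymethoxy)-4-methylbenzoate
Conditions: MOMCl (1.05 equiv), i-Pr2NEt (1.2 equiv), CH2Cl2, 0 °C to rt
Reagents that add atoms: chloromethyl methyl ether, COCCl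
Why: O-alkylation of one of two equivalent phenols; once the first acetal is on, the remaining hydroxyl is held in a strong hydrogen bond to the ester carbonyl and reacts much more slowly under amine-base conditions, so one equivalent of reagent should give mainly the mono-ether.

Step 2
Reactants: 2 methyl 2-hydroxy-6-(methoxymethoxy)-4-methylbenzoate, 3 2-chloro-N-methoxy-N-methylacetamide
Product: 4 methyl 2-{2-[methoxy(methyl)amino]-2-oxoethoxy}-6-(methoxymethoxy)-4-methylbenzoate
Conditions: 3 (1.2 equiv), K2CO3 (2 equiv), DMF, 60 °C
Reagents that add atoms: 2-chloro-N-methoxy-N-methylacetamide (compound 3), CON(C)C(=O)CCl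
Why: Williamson ether synthesis with an activated alpha-chloro amide; the amide alpha-protons are far too weakly acidic for K2CO3 to start a Dieckmann closure onto the neighbouring ester.

Step 3
Reactants: 5 methyl 2,4-dioxopentanoate, 4 methyl 2-{2-[methoxy(methyl)amino]-2-oxoethoxy}-6-(methoxymethoxy)-4-methylbenzoate
Product: 8 methyl 7-[2-(methoxycarbonyl)-3-(methoxymethoxy)-5-methylphenoxy]-2,4,6-trioxoheptanoate, via acetopyruvate dianion 6 (not isolated), via tetrahedral hemiaminal adduct 7 (not isolated)
Conditions: 5 (1.5 equiv), LiN(i-Pr)2 (3.1 equiv), THF, −78 to −30 °C; then 4 (1.0 equiv), −78 to −20 °C; AcOH, −78 °C; pH 5 aqueous work-up; excess 5 removed under high vacuum, crude 8 used at once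
Reagents that add atoms: methyl 2,4-dioxopentanoate (compound 5), COC(=O)C(=O)CC(C)=O
Why: Terminal acylation of a 1,3-dicarbonyl dianion by an N-methoxy-N-methylamide (Weinreb ketone synthesis): the second deprotonation of 5 can only take place at the C5 methyl, and that carbon is the most nucleophilic site of 6. The lithium-chelated adduct 7 does not collapse until the acidic quench, so the new ketone is protected from a second addition and from premature cyclisation. The hindered 2,6-disubstituted ring B ester of 4 should not compete with the amide carbonyl at low temperature.

Step 4
Reactants: 8 methyl 7-[2-(methoxycarbonyl)-3-(methoxymethoxy)-5-methylphenoxy]-2,4,6-trioxoheptanoate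
Product: 10 methyl 3,5-dihydroxy-2-[2-(methoxycarbonyl)-3-(methoxymethoxy)-5-methylphenoxy]benzoate, via cyclic aldol adduct 9 (not isolated)
Conditions: K2CO3 (3 equiv), MeOH, 0 °C to rt (40 °C if slow); then AcOH to pH 5
Reagents that add atoms: none
Why: K2CO3 in methanol converts 8 into its enolates, and although the C3 and C5 methylenes are the most acidic sites, fast proton exchange makes the enolate of the C6 ketone towards C7 available; the aryloxy group acidifies C7–H, which helps. C7 adds to the C2 ketone, the most electrophilic carbonyl of the chain because the ester activates it, to give aldolate 9; hydroxide is then lost by an E1cB process (C7–H is alpha to the C6 ketone) and the two remaining ketones enolise, so the sequence ends irreversibly in the aromatic ring. The closest known reaction type is the base-induced aldol cyclisation of 2,4,6-triketones (heptane-2,4,6-trione to 3,5-dihydroxytoluene) and of 3,5,7-triketo esters to resorcylates. The ring closes in the 6-(enolendo)-exo-trig mode: C7 and the C6=C7 enolate double bond lie inside the forming six-membered ring and the C2 carbonyl oxygen lies outside. The two stereocentres of 9 are formed without control and are erased on aromatisation, so none has to be set. The step needs C7-to-C2 closure to win over three other paths: O-cyclisation to a 4-pyranone, Claisen closure of C5 onto the C1 ester to a five-membered trione, and Dieckmann closure of C7 onto the ring B ester to a benzofuranone. The substrate secures this because C7 can reach a ketone only through a six-membered transition state and the ester end has no enolisable carbon, so one aldol mode exists; pyranone formation is acid-promoted and is disfavoured in base. An ester-activated ketone should take up an enolate much faster than either ester undergoes acyl substitution: C5 is a stabilised diketonate, an alkali carbonate offers no chelating divalent metal to favour C-acylation, and the ring B ester is twisted and shielded by two ortho substituents.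

Step 5
Reactants: 10 methyl 3,5-dihydroxy-2-[2-(methoxycarbonyl)-3-(methoxymethoxy)-5-methylphenoxy]benzoate
Product: 11 methyl 3-hydroxy-5-methoxy-2-[2-(methoxycarbonyl)-3-(methoxymethoxy)-5-methylphenoxy]benzoate
Conditions: Cs2CO3 (2.5 equiv), DMF, −10 °C; MeI (1.0 equiv, slow addition), −10 °C to rt
Reagents that add atoms: iodomethane, CI
Why: Williamson methylation under conditions where both phenols are present as phenoxides, so that selectivity depends on nucleophilicity and not on acidity; the C5 oxygen lies between two ring CH groups and is the more basic, whereas the C3 oxygen is shielded by the twisted ring B and its ortho ester, so one equivalent of MeI should go mainly to the C5 oxygen.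

Step 6
Reactants: 11 methyl 3-hydroxy-5-methoxy-2-[2-(methoxycarbonyl)-3-(methoxymethoxy)-5-methylphenoxy]benzoate
Product: 12 methyl 5-methoxy-3-(methoxymethoxy)-2-[2-(methoxycarbonyl)-3-(methoxymethoxy)-5-methylphenoxy]benzoate
Conditions: NaH (1.3 equiv), MOMCl (1.5 equiv), DMF, 0 °C to rt
Reagents that add atoms: chloromethyl methyl ether, COCCl
Why: Standard acetal protection of a hindered phenol through its sodium phenoxide; it keeps a free phenol away from the hydride and the acid chloride and lets both phenols be freed together at the end.

Step 7
Reactants: 12 methyl 5-methoxy-3-(methoxymethoxy)-2-[2-(methoxycarbonyl)-3-(methoxymethoxy)-5-methylphenoxy]benzoate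
Product: 13 methyl 2-[2-(hydroxymethyl)-4-methoxy-6-(methoxymethoxy)phenoxy]-6-(methoxymethoxy)-4-methylbenzoate
Conditions: i-Bu2AlH (2.3 equiv), CH2Cl2, −78 °C; aqueous KNaC4H4O6 (potassium sodium tartrate) work-up
Reagents that add atoms: none
Why: Ester-to-alcohol reduction with an aluminium hydride; the ring A ester has one ortho substituent and only meta oxygens, while the ring B ester is flanked by two ortho oxygens that shield it and reduce its electrophilicity by donation, so at −78 °C with a small excess the ring A ester should react selectively.

Step 8
Reactants: 13 methyl 2-[2-(hydroxymethyl)-4-methoxy-6-(methoxymethoxy)phenoxy]-6-(methoxymethoxy)-4-methylbenzoate, 14 palmitoyl chloride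
Product: 15 methyl 2-{2-[(hexadecanoyloxy)methyl]-4-methoxy-6-(methoxymethoxy)phenoxy}-6-(methoxymethoxy)-4-methylbenzoate
Conditions: 14 (1.2 equiv), Et3N (1.5 equiv), DMAP (0.1 equiv), CH2Cl2, 0 °C to rt
Reagents that add atoms: palmitoyl chloride (compound 14), CCCCCCCCCCCCCCCC(=O)Cl
Why: DMAP-catalysed acylation of a primary benzylic alcohol by an acid chloride; no other nucleophilic group is free in 13.

Step 9
Reactants: 15 methyl 2-{2-[(hexadecanoyloxy)methyl]-4-methoxy-6-(methoxymethoxy)phenoxy}-6-(methoxymethoxy)-4-methylbenzoate
Product: 16 betaethrin E, methyl 2-{2-[(hexadecanoyloxy)methyl]-6-hydroxy-4-methoxyphenoxy}-6-hydroxy-4-methylbenzoate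
Conditions: ZnBr2 (3 equiv), n-PrSH (5 equiv), CH2Cl2, 0 °C to rt
Reagents that add atoms: none
Why: Lewis-acid-promoted acetal exchange: ZnBr2 activates each aryl acetal and the thiol captures the methoxymethyl cation as a thioacetal, so the electron-rich ring A is not alkylated; the conditions are non-hydrolytic, so the benzylic palmitate and the methyl ester should remain.

## Compound list

1 | methyl 2,6-dihydroxy-4-methylbenzoate | COC(=O)c1c(O)cc(C)cc1O | starting material
2 | methyl 2-hydroxy-6-(methoxymethoxy)-4-methylbenzoate | COCOc1cc(C)cc(O)c1C(=O)OC | intermediate
3 | 2-chloro-N-methoxy-N-methylacetamide | CON(C)C(=O)CCl | starting material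
4 | methyl 2-{2-[methoxy(methyl)amino]-2-oxoethoxy}-6-(methoxymethoxy)-4-methylbenzoate | CON(C)C(=O)COc1cc(C)cc(OCOC)c1C(=O)OC | intermediate
5 | methyl 2,4-dioxopentanoate | COC(=O)C(=O)CC(C)=O | starting material
6 | dilithium 1-methoxy-1-oxopenta-2,4-diene-2,4-diolate (dianion of 5; not isolated) | COC(=O)C([O-])=CC([O-])=C.[Li+].[Li+] | intermediate
7 | dilithium 1-methoxy-6-[methoxy(methyl)amino]-7-[2-(methoxycarbonyl)-3-(methoxymethoxy)-5-methylphenoxy]-1,4-dioxohept-2-ene-2,6-diolate (racemic tetrahedral adduct; not isolated) | COC(=O)C([O-])=CC(=O)CC([O-])(COc1cc(C)cc(OCOC)c1C(=O)OC)N(C)OC.[Li+].[Li+] | intermediate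
8 | methyl 7-[2-(methoxycarbonyl)-3-(methoxymethoxy)-5-methylphenoxy]-2,4,6-trioxoheptanoate | COC(=O)C(=O)CC(=O)CC(=O)COc1cc(C)cc(OCOC)c1C(=O)OC | intermediate
9 | methyl 1-hydroxy-2-[2-(methoxycarbonyl)-3-(methoxymethoxy)-5-methylphenoxy]-3,5-dioxocyclohexane-1-carboxylate (mixture of racemic diastereomers; not isolated) | COC(=O)C1(O)CC(=O)CC(=O)C1Oc1cc(C)cc(OCOC)c1C(=O)OC | intermediate
10 | methyl 3,5-dihydroxy-2-[2-(methoxycarbonyl)-3-(methoxymethoxy)-5-methylphenoxy]benzoate | COC(=O)c1cc(O)cc(O)c1Oc1cc(C)cc(OCOC)c1C(=O)OC | intermediate
11 | methyl 3-hydroxy-5-methoxy-2-[2-(methoxycarbonyl)-3-(methoxymethoxy)-5-methylphenoxy]benzoate | COC(=O)c1cc(OC)cc(O)c1Oc1cc(C)cc(OCOC)c1C(=O)OC | intermediate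
12 | methyl 5-methoxy-3-(methoxymethoxy)-2-[2-(methoxycarbonyl)-3-(methoxymethoxy)-5-methylphenoxy]benzoate | COC(=O)c1cc(OC)cc(OCOC)c1Oc1cc(C)cc(OCOC)c1C(=O)OC | intermediate
13 | methyl 2-[2-(hydroxymethyl)-4-methoxy-6-(methoxymethoxy)phenoxy]-6-(methoxymethoxy)-4-methylbenzoate | OCc1cc(OC)cc(OCOC)c1Oc1cc(C)cc(OCOC)c1C(=O)OC | intermediate
14 | palmitoyl chloride (hexadecanoyl chloride) | CCCCCCCCCCCCCCCC(=O)Cl | starting material
15 | methyl 2-{2-[(hexadecanoyloxy)methyl]-4-methoxy-6-(methoxymethoxy)phenoxy}-6-(methoxymethoxy)-4-methylbenzoate | CCCCCCCCCCCCCCCC(=O)OCc1cc(OC)cc(OCOC)c1Oc1cc(C)cc(OCOC)c1C(=O)OC | intermediate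
16 | betaethrin E, methyl 2-{2-[(hexadecanoyloxy)methyl]-6-hydroxy-4-methoxyphenoxy}-6-hydroxy-4-methylbenzoate | CCCCCCCCCCCCCCCC(=O)OCc1cc(OC)cc(O)c1Oc1cc(C)cc(O)c1C(=O)OC | target

## Step count and least certain steps

Total: 9 steps. Longest linear sequence: 9 steps (1 to 16); compounds 3, 5 and 14 are bought.

**Step 4 (key step).** The closure may take an acyl-substitution course instead of the aldol course: the central diketonate carbon may attack the chain ester, or the terminal enolate may attack the ring B ester. Methoxide may also fragment the oxalyl ketone by retro-Claisen attack, or the polyanion may simply stall because the terminal enolate is too scarce. The fallback folds the chain at the carboxylate oxidation level, where Claisen closure at C1 is impossible. It sets out from 8. Dilute aqueous KOH at 0 °C to rt first hydrolyses the very labile alpha-keto ester to 7-[2-(methoxycarbonyl)-3-(methoxymethoxy)-5-methylphenoxy]-2,4,6-trioxoheptanoic acid F2 (as its salt; the hindered ring B ester should survive). In the same mildly basic water this should cyclise by the same aldol, the way triketo acids do, to 3,5-dihydroxy-2-[2-(methoxycarbonyl)-3-(methoxymethoxy)-5-methylphenoxy]benzoic acid F3. Carboxylate-selective esterification (KHCO3, MeI, DMF) then comes back to the route at 10.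

**Step 3.** The strongly basic dianion may remove a proton from the aryloxyacetamide instead of adding to it, which would return starting material or trigger closure of the amide enolate onto the ring B ester. The dianion may also condense with itself through its own ester, and the product may cyclodehydrate during an acidic work-up. The fallback builds the chain in the opposite order and sets out from 4. Addition of the lithium enolate of acetone (LiN(i-Pr)2, acetone, THF, −78 °C) should give the 1,3-diketone methyl 2-[(2,4-dioxopentyl)oxy]-6-(methoxymethoxy)-4-methylbenzoate F1. A crossed Claisen condensation with dimethyl oxalate under NaOMe in MeOH, which under reversible conditions acylates the terminal methyl of a 1,3-diketone, then comes back to the route at 8. The sodium enolate so formed can be taken straight into step 4.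

**Step 5.** Site selectivity between the two phenoxides may be poor, and methylation may run on to the dimethyl ether or occur on the ring carbon between the two oxygens. The fallback uses a bulky silyl group, which discriminates by size far better than MeI, and sets out from 10. Silylation with i-Pr3SiCl and imidazole in DMF at 0 °C should take the open hydroxyl only, giving methyl 3-hydroxy-2-[2-(methoxycarbonyl)-3-(methoxymethoxy)-5-methylphenoxy]-5-[(triisopropylsilyl)oxy]benzoate F4. Acetal protection of the hindered hydroxyl (MOMCl, i-Pr2NEt, CH2Cl2) gives methyl 3-(methoxymethoxy)-2-[2-(methoxycarbonyl)-3-(methoxymethoxy)-5-methylphenoxy]-5-[(triisopropylsilyl)oxy]benzoate F5. CsF and MeI in DMF then remove the silyl group to the phenoxide of methyl 5-hydroxy-3-(methoxymethoxy)-2-[2-(methoxycarbonyl)-3-(methoxymethoxy)-5-methylphenoxy]benzoate F6 and methylate it in the same flask. This comes back to the route at 12.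

**Step 7.** Reduction may run on to the ring B ester or stop partly at the aldehyde. The fallback separates the two esters by hydrolysis rate and then uses a reductant that is selective for acids. It sets out from 12. LiOH in THF/H2O at rt should saponify only the less hindered ring A ester, since 2,6-disubstituted benzoates resist acyl–oxygen hydrolysis, to give 5-methoxy-3-(methoxymethoxy)-2-[2-(methoxycarbonyl)-3-(methoxymethoxy)-5-methylphenoxy]benzoic acid F7. BH3·SMe2 in THF reduces the carboxylic acid in the presence of the methyl ester and comes back to the route at 13.

**Step 9.** The palmitoyl group may be cleaved or transferred, the released methoxymethyl cation may attack ring A if it is not trapped fast enough, and the acetal that lacks a neighbouring ester may be removed incompletely. The fallback reverses the order of deprotection and acylation and sets out from 13. HCl in MeOH removes both acetals to give the triol methyl 2-hydroxy-6-[2-hydroxy-6-(hydroxymethyl)-4-methoxyphenoxy]-4-methylbenzoate F8. A Mitsunobu esterification with palmitic acid (PPh3, DIAD, THF, 0 °C) then activates only the aliphatic alcohol and uses the carboxylic acid, which is far more acidic than either phenol, as the nucleophile. This comes back to the route at 16.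

## Further compounds

F1 | step 3 | methyl 2-[(2,4-dioxopentyl)oxy]-6-(methoxymethoxy)-4-methylbenzoate | CC(=O)CC(=O)COc1cc(C)cc(OCOC)c1C(=O)OC
F2 | step 4 | 7-[2-(methoxycarbonyl)-3-(methoxymethoxy)-5-methylphenoxy]-2,4,6-trioxoheptanoic acid | OC(=O)C(=O)CC(=O)CC(=O)COc1cc(C)cc(OCOC)c1C(=O)OC
F3 | step 4 | 3,5-dihydroxy-2-[2-(methoxycarbonyl)-3-(methoxymethoxy)-5-methylphenoxy]benzoic acid | OC(=O)c1cc(O)cc(O)c1Oc1cc(C)cc(OCOC)c1C(=O)OC
F4 | step 5 | methyl 3-hydroxy-2-[2-(methoxycarbonyl)-3-(methoxymethoxy)-5-methylphenoxy]-5-[(triisopropylsilyl)oxy]benzoate | COC(=O)c1cc(O[Si](C(C)C)(C(C)C)C(C)C)cc(O)c1Oc1cc(C)cc(OCOC)c1C(=O)OC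
F5 | step 5 | methyl 3-(methoxymethoxy)-2-[2-(methoxycarbonyl)-3-(methoxymethoxy)-5-methylphenoxy]-5-[(triisopropylsilyl)oxy]benzoate | COC(=O)c1cc(O[Si](C(C)C)(C(C)C)C(C)C)cc(OCOC)c1Oc1cc(C)cc(OCOC)c1C(=O)OC
F6 | step 5 | methyl 5-hydroxy-3-(methoxymethoxy)-2-[2-(methoxycarbonyl)-3-(methoxymethoxy)-5-methylphenoxy]benzoate | COC(=O)c1cc(O)cc(OCOC)c1Oc1cc(C)cc(OCOC)c1C(=O)OC
F7 | step 7 | 5-methoxy-3-(methoxymethoxy)-2-[2-(methoxycarbonyl)-3-(methoxymethoxy)-5-methylphenoxy]benzoic acid | OC(=O)c1cc(OC)cc(OCOC)c1Oc1cc(C)cc(OCOC)c1C(=O)OC
F8 | step 9 | methyl 2-hydroxy-6-[2-hydroxy-6-(hydroxymethyl)-4-methoxyphenoxy]-4-methylbenzoate | OCc1cc(OC)cc(O)c1Oc1cc(C)cc(O)c1C(=O)OC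
A1 | alternative 1 | methyl 2-[2-({[tert-butyl(dimethyl)silyl]oxy}methyl)-4-methoxy-6-(methoxymethoxy)phenoxy]-4-methyl-6-[(2,2-dimethylpropanoyl)oxy]benzoate | COC(=O)c1c(OC(=O)C(C)(C)C)cc(C)cc1Oc1c(OCOC)cc(OC)cc1CO[Si](C)(C)C(C)(C)C
A2 | alternative 1 | methyl 4-[(2,2-dimethylpropanoyl)oxy]-6-methyl-2-oxo-2H-pyran-3-carboxylate | COC(=O)C1=C(OC(=O)C(C)(C)C)C=C(C)OC1=O
A3 | alternative 1 | tert-butyl{[2-(ethynyloxy)-5-methoxy-3-(methoxymethoxy)phenyl]methoxy}dimethylsilane | C#COc1c(OCOC)cc(OC)cc1CO[Si](C)(C)C(C)(C)C
A4 | alternative 2 | 2-{4-methoxy-2-(methoxymethoxy)-6-[(methoxymethoxy)methyl]phenoxy}-6-(methoxymethoxy)-4-methylbenzoic acid | COCOCc1cc(OC)cc(OCOC)c1Oc1cc(C)cc(OCOC)c1C(=O)O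
A5 | alternative 2 | 3-(methoxymethoxy)-5-methyl-2-(trimethylsilyl)phenyl trifluoromethanesulfonate | COCOc1cc(C)cc(OS(=O)(=O)C(F)(F)F)c1[Si](C)(C)C
A6 | alternative 2 | 4-methoxy-2-(methoxymethoxy)-6-[(methoxymethoxy)methyl]phenol | COCOCc1cc(OC)cc(OCOC)c1O
A7 | alternative 3 | methyl 3-hydroxy-5-methoxy-2-[2-(methoxycarbonyl)-3-(methoxymethoxy)-5-methylphenoxy]benzoate | COC(=O)c1cc(OC)cc(O)c1Oc1cc(C)cc(OCOC)c1C(=O)OC
A8 | alternative 3 | methyl 2-(diazoacetyl)-3-[2-(methoxycarbonyl)-3-(methoxymethoxy)-5-methylphenoxy]prop-2-enoate (either alkene isomer) | COC(=O)C(=COc1cc(C)cc(OCOC)c1C(=O)OC)C(=O)C=[N+]=[N-]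
A9 | alternative 3 | methoxyethyne | COC#C
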